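## Retrosynthetic overview

- The cyclohexene ring is never built: it is (R)-carvone (**1**). Its C5 centre directs C10 (Michael addition anti to isopropenyl) and C7 (epoxidation, Wharton, Mitsunobu), giving allylic tosylacetate **6**.
- The 3β-hydroxydecalin is disconnected to an (S)-epoxy-polyene. The epoxide comes from methyl (R)-glycidate (**7**), the E,E-diene from geranyl acetate (**10**); together they give bromide **16**.
- Key disconnection, C9–C12: decarboxylative Ireland–Claisen [3,3] rearrangement **17** → **18** (**17** is **6** C-alkylated with **16**). It moves the C7–O stereochemistry to C9 and shifts the alkene to C7=C8.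
- Last: desulfonylation to **19**, then Ti(III) radical bicyclisation, in which the epoxide centre controls C5', C10' and C9'.
- Ring order: carvone ring (bought) → decalin ring A → decalin ring B (both in the final cascade).

Assumptions: the target is the normal-series 3β-ol as drawn. Compounds **2**/**3** are used as C6 epimer mixtures (re-enolised in step 3), and the sulfonyl-bearing carbons of **13**, **17**, **18** are epimer mixtures removed on desulfonylation. The route is designed from known reaction types and has not been run; steps 3, 4 and 15 have no close precedent on these substrates.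

## Route

**Step 1**
Reactants: **1** (R)-carvone
Product: **2** (5R,6RS)-2,6-dimethyl-5-(prop-1-en-2-yl)cyclohex-2-en-1-one
Conditions: LDA, THF, −78 °C; MeI
Reagents that add atoms: iodomethane, CI
Why: Kinetic α'-enolate alkylation at C6; the new centre is re-enolised later, so its configuration does not matter.

**Step 2**
Reactants: **2**
Product: **3** (1R,4R,6R)-1,3-dimethyl-4-(prop-1-en-2-yl)-7-oxabicyclo[4.1.0]heptan-2-one (epoxide anti to isopropenyl)
Conditions: 30% H2O2, aq NaOH, MeOH, 0 °C
Reagents that add atoms: hydrogen peroxide, OO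
Why: Weitz–Scheffer nucleophilic epoxidation; as with carvone itself, hydroperoxide adds axially to the face opposite the isopropenyl group.

**Step 3**
Reactants: **3**
Product: **4** methyl 3-[(1R,3S,4S,6R)-1,3-dimethyl-2-oxo-4-(prop-1-en-2-yl)-7-oxabicyclo[4.1.0]heptan-3-yl]propanoate
Conditions: LDA, THF, −78 °C; methyl acrylate (1.1 equiv), −78 °C; AcOH quench
Reagents that add atoms: methyl acrylate, C=CC(=O)OC
Why: Enolate Michael addition anti to the adjacent (pseudo-axial) isopropenyl sets C10 with methyl cis and the propanoate chain trans to isopropenyl; with the enone masked as the epoxide, the second intramolecular Michael that plagues carvone dienolates cannot occur.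

**Step 4**
Reactants: **4**
Product: **5** methyl 3-[(1R,4R,6S)-4-hydroxy-1,3-dimethyl-6-(prop-1-en-2-yl)cyclohex-2-en-1-yl]propanoate (OH trans to isopropenyl)
Conditions: N2H4·H2O, AcOH, MeOH, 0 °C → rt
Reagents that add atoms: none
Why: Wharton transposition; the epoxide C–O bond is retained, so the carbinol keeps the epoxide configuration while the alkene moves next to the quaternary carbon.

**Step 5**
Reactants: **5**
Product: **6** methyl 3-[(1R,4S,6S)-1,3-dimethyl-6-(prop-1-en-2-yl)-4-(tosylacetoxy)cyclohex-2-en-1-yl]propanoate (ester oxygen cis to isopropenyl)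
Conditions: TsCH2CO2H, PPh3, DIAD, THF, 0 °C → rt
Reagents that add atoms: (4-methylbenzenesulfonyl)acetic acid, Cc1ccc(cc1)S(=O)(=O)CC(=O)O
Why: Mitsunobu esterification inverts the allylic carbinol to the β-face needed for step 15; SN2' is blocked by the neopentyl alkene terminus.

**Step 6**
Reactants: **7** methyl (R)-oxirane-2-carboxylate (methyl (R)-glycidate, L-serine-derived)
Product: **8** 2-[(2R)-oxiran-2-yl]propan-2-ol
Conditions: MeMgCl (2.2 equiv), THF, −78 → −30 °C
Reagents that add atoms: methylmagnesium chloride, C[Mg]Cl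
Why: Double Grignard addition to the ester is faster than epoxide opening at low temperature; the stereocentre is untouched.

**Step 7**
Reactants: **8**
Product: **9** (2S)-3-methyl-1-(phenylsulfonyl)butane-2,3-diol
Conditions: PhSO2Na, NH4Cl, EtOH–H2O, 80 °C
Reagents that add atoms: sodium benzenesulfinate, [Na+].[O-]S(=O)c1ccccc1
Why: Sulfinate S-alkylation opens the terminal epoxide at CH2 (any Payne isomer funnels through the same terminal epoxide), leaving the carbinol centre intact.

**Step 8**
Reactants: **10** geranyl acetate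
Product: **11** (2E,6E)-8-hydroxy-3,7-dimethylocta-2,6-dien-1-yl acetate
Conditions: SeO2 (cat.), t-BuOOH, CH2Cl2, rt; NaBH4 work-up
Reagents that add atoms: tert-butyl hydroperoxide, CC(C)(C)OO
Why: Sharpless SeO2 allylic oxidation (ene/[2,3]) is selective for the terminal E-methyl group.

**Step 9**
Reactants: **11**
Product: **12** (2E,6E)-8-bromo-3,7-dimethylocta-2,6-dien-1-yl acetate
Conditions: CBr4, PPh3, CH2Cl2, 0 °C
Reagents that add atoms: carbon tetrabromide, BrC(Br)(Br)Br
Why: Appel bromination of the primary allylic alcohol without allylic transposition.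

**Step 10**
Reactants: **9** and **12**
Product: **13** (2E,6E,10S)-10,11-dihydroxy-3,7,11-trimethyl-9-(phenylsulfonyl)dodeca-2,6-dien-1-yl acetate (C9 epimers)
Conditions: **9**, n-BuLi (3.1 equiv), THF–HMPA, −78 → −30 °C; then **12**, −78 °C
Reagents that add atoms: none
Why: Alkylation of the β-oxido α-sulfonyl carbanion by SN2 at the allylic bromide; the alkoxide form prevents β-elimination, and the non-allylic sulfone avoids alkene scrambling on later removal.

**Step 11**
Reactants: **13**
Product: **14** (2E,6E,10R)-10,11-dihydroxy-3,7,11-trimethyldodeca-2,6-dien-1-yl acetate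
Conditions: SmI2, HMPA, THF, t-BuOH, −20 °C
Reagents that add atoms: none
Why: Reductive desulfonylation; a free β-hydroxy sulfone is reduced rather than eliminated, and the allylic acetate survives.

**Step 12**
Reactants: **14**
Product: **15** (2E,6E)-9-[(2S)-3,3-dimethyloxiran-2-yl]-3,7-dimethylnona-2,6-dien-1-ol ((S)-10,11-epoxyfarnesol)
Conditions: MsCl, pyridine, CH2Cl2, 0 °C; then K2CO3, MeOH, rt
Reagents that add atoms: none
Why: Selective mesylation of the secondary OH, then intramolecular Williamson closure by the tertiary alkoxide with inversion (R-diol → S-epoxide); the acetate is methanolysed in the same pot.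

**Step 13**
Reactants: **15**
Product: **16** (S)-10,11-epoxyfarnesyl bromide
Conditions: MsCl, Et3N, THF, −45 °C; LiBr, THF, 0 °C
Reagents that add atoms: lithium bromide, [Li+].[Br-]
Why: Allylic mesylate/bromide exchange under non-acidic conditions that leave the trisubstituted epoxide intact.

**Step 14**
Reactants: **6** and **16**
Product: **17** (1S,4R,5S)-4-(3-methoxy-3-oxopropyl)-2,4-dimethyl-5-(prop-1-en-2-yl)cyclohex-2-en-1-yl (4E,8E)-11-[(2S)-3,3-dimethyloxiran-2-yl]-5,9-dimethyl-2-(4-methylbenzenesulfonyl)undeca-4,8-dienoate (C2 epimers)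
Conditions: Cs2CO3, DMF, 0 °C → rt
Reagents that add atoms: none
Why: Malonate-type C-alkylation of the sulfonylacetate (pKa ≈ 12) under mild base, which the methyl ester and epoxide tolerate.

**Step 15 (key step)**
Reactants: **17**
Product: **18** methyl 3-[(1S,2S,6S)-2-{(3E,7E)-10-[(2S)-3,3-dimethyloxiran-2-yl]-4,8-dimethyl-1-(4-methylbenzenesulfonyl)deca-3,7-dien-1-yl}-1,3-dimethyl-6-(prop-1-en-2-yl)cyclohex-3-en-1-yl]propanoate (sulfonyl-carbon epimers)
Conditions: BSA (3 equiv), KOAc (0.2 equiv), toluene, 110–150 °C (sealed tube or microwave)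
Reagents that add atoms: none
Why: Decarboxylative Claisen rearrangement (Ireland–Claisen [3,3] of the in-situ silyl ketene acetal, then loss of CO2); it is suprafacial, so the β C7–O bond becomes the β C9–C12 bond (cis to the C10 methyl and isopropenyl) and the alkene moves to C7=C8.

**Step 16**
Reactants: **18**
Product: **19** methyl 3-[(1S,2S,6S)-2-{(3E,7E)-10-[(2S)-3,3-dimethyloxiran-2-yl]-4,8-dimethyldeca-3,7-dien-1-yl}-1,3-dimethyl-6-(prop-1-en-2-yl)cyclohex-3-en-1-yl]propanoate
Conditions: Na(Hg) 5%, Na2HPO4, MeOH–THF, −20 → 0 °C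
Reagents that add atoms: none
Why: Buffered reductive desulfonylation of a non-allylic alkyl aryl sulfone; ester, epoxide and alkenes are inert.

**Step 17**
Reactants: **19**
Product: **20** methyl lansiolate
Conditions: Cp2TiCl2 (0.3 equiv), Mn, TMSCl, 2,4,6-collidine, THF, rt; then TBAF
Reagents that add atoms: none
Why: Ti(III) (Nugent–RajanBabu) epoxy-polyene radical bicyclisation through a chair–chair array with the C3'–OTi equatorial gives the trans-decalin (3β-OH, 5α-H, 10β-Me, 9α-H) from the S-epoxide and E,E-alkenes; Ti trapping and β-H elimination give the exocyclic methylene (endocyclic isomers are the expected minor by-products).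

## Compound list

1 | (R)-carvone | C=C(C)[C@@H]1CC=C(C)C(=O)C1 | starting material
2 | (5R,6RS)-6-methylcarvone | C=C(C)[C@@H]1CC=C(C)C(=O)C1C | intermediate
3 | (1R,4R,6R)-1,3-dimethyl-4-isopropenyl-7-oxabicyclo[4.1.0]heptan-2-one | C=C(C)[C@@H]1C[C@H]2O[C@@]2(C)C(=O)C1C | intermediate
4 | methyl 3-[(1R,3S,4S,6R)-1,3-dimethyl-2-oxo-4-isopropenyl-7-oxabicyclo[4.1.0]heptan-3-yl]propanoate | C=C(C)[C@@H]1C[C@H]2O[C@@]2(C)C(=O)[C@@]1(C)CCC(=O)OC | intermediate
5 | methyl 3-[(1R,4R,6S)-4-hydroxy-1,3-dimethyl-6-isopropenylcyclohex-2-en-1-yl]propanoate | C=C(C)[C@@H]1C[C@@H](O)C(C)=C[C@@]1(C)CCC(=O)OC | intermediate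
6 | methyl 3-[(1R,4S,6S)-1,3-dimethyl-6-isopropenyl-4-(tosylacetoxy)cyclohex-2-en-1-yl]propanoate | C=C(C)[C@@H]1C[C@H](OC(=O)CS(=O)(=O)c2ccc(C)cc2)C(C)=C[C@@]1(C)CCC(=O)OC | intermediate
7 | methyl (R)-glycidate | COC(=O)[C@H]1CO1 | starting material
8 | 2-[(2R)-oxiran-2-yl]propan-2-ol | CC(C)(O)[C@H]1CO1 | intermediate
9 | (2S)-3-methyl-1-(phenylsulfonyl)butane-2,3-diol | CC(C)(O)[C@H](O)CS(=O)(=O)c1ccccc1 | intermediate
10 | geranyl acetate | CC(=O)OC/C=C(C)/CCC=C(C)C | starting material
11 | (2E,6E)-8-hydroxygeranyl acetate | CC(=O)OC/C=C(C)/CC/C=C(C)/CO | intermediate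
12 | (2E,6E)-8-bromogeranyl acetate | CC(=O)OC/C=C(C)/CC/C=C(C)/CBr | intermediate
13 | (2E,6E,10S)-10,11-dihydroxy-9-(phenylsulfonyl)farnesyl acetate | CC(=O)OC/C=C(C)/CC/C=C(C)/CC(S(=O)(=O)c1ccccc1)[C@@H](O)C(C)(C)O | intermediate
14 | (2E,6E,10R)-10,11-dihydroxyfarnesyl acetate | CC(=O)OC/C=C(C)/CC/C=C(C)/CC[C@@H](O)C(C)(C)O | intermediate
15 | (S)-10,11-epoxyfarnesol | OC/C=C(C)/CC/C=C(C)/CC[C@@H]1OC1(C)C | intermediate
16 | (S)-10,11-epoxyfarnesyl bromide | BrC/C=C(C)/CC/C=C(C)/CC[C@@H]1OC1(C)C | intermediate
17 | C-alkylated allylic tosylacetate (name in step 14) | C=C(C)[C@@H]1C[C@H](OC(=O)C(C/C=C(C)/CC/C=C(C)/CC[C@@H]2OC2(C)C)S(=O)(=O)c2ccc(C)cc2)C(C)=C[C@@]1(C)CCC(=O)OC | intermediate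
18 | rearranged sulfone (name in step 15) | C=C(C)[C@@H]1CC=C(C)[C@H](C(C/C=C(C)/CC/C=C(C)/CC[C@@H]2OC2(C)C)S(=O)(=O)c2ccc(C)cc2)[C@@]1(C)CCC(=O)OC | intermediate
19 | epoxy-polyene cyclisation precursor (name in step 16) | C=C(C)[C@@H]1CC=C(C)[C@H](CC/C=C(C)/CC/C=C(C)/CC[C@@H]2OC2(C)C)[C@@]1(C)CCC(=O)OC | intermediate
20 | methyl lansiolate; methyl 3-[(1S,2S,6S)-2-{2-[(1S,4aR,6S,8aR)-6-hydroxy-5,5,8a-trimethyl-2-methylidenedecahydronaphthalen-1-yl]ethyl}-1,3-dimethyl-6-(prop-1-en-2-yl)cyclohex-3-en-1-yl]propanoate | C=C(C)[C@@H]1CC=C(C)[C@H](CC[C@H]2C(=C)CC[C@H]3C(C)(C)[C@@H](O)CC[C@]23C)[C@@]1(C)CCC(=O)OC | target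

## Summary

Total steps: 17. Longest linear sequence: 10 (geranyl acetate **10** → **20**, steps 8–17; the carvone branch is 9).

Three steps most likely to fail, each with a fallback that changes the approach:

1. **Step 15** — the [3,3] shift must form a bond to a carbon next to the quaternary centre, from an α-substituted sulfonylacetate, in a cis-carveyl-type ring that must flip to put the C–O bond axial. Fallback: run the decarboxylative Claisen on unalkylated **6** (less congested) to the tosylmethyl compound, saponify the methyl ester, alkylate the carboxylate/α-sulfonyl dianion with **16**, then re-esterify with TMSCHN2 before steps 16–17.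
2. **Step 4** — Wharton hydrazone formation at a ketone flanked by two fully substituted carbons, with possible ester hydrazinolysis. Fallback: reduce the ketone (NaBH4), convert the epoxy alcohol to its imidazolyl thiocarbonate, and use Bu3SnH/AIBN radical epoxide fragmentation to reach the same allylic alcohol **5**.
3. **Step 3** — yield and facial selectivity of the Michael addition on the epoxy-ketone enolate. Fallback: alkylate **2** with allyl bromide before epoxidation (anti to isopropenyl), then hydroborate/oxidise and esterify the allyl group to the propanoate before continuing with steps 2 and 4.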